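**Retrosynthetic overview**

1. Both CH2 bridges are disconnected last (Mannich base → quinone methide → C-alkylation of a phloroglucinol carbon): ring C–CH2–ring B is made first and the chiral ring A is attached at the end.
2. Ring A (C1 ring C=O, C2 acetyl-bearing, C3, C4 quaternary with methyl and geranyl, C5, C6 bridge carbon) is a cyclohexane-1,3,5-trione: C5–C6–C1 is a malonyl unit and C2 and C4 are the two α-carbons of the C3 carbonyl. C2 is a β-diketone carbon and C4 is quaternary, so no aromatisation can intervene.
3. Ring A is therefore closed in one [3+3] double C-acylation (bonds C4–C5 and C1–C2) of an acyclic silyl dienol ether, which carries the acetyl group as its enol ether, with malonyl dichloride. The dienol ether precursor comes from 4-methoxypent-3-en-2-one by two α′-alkylations (geranyl bromide, MeI).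
4. C4 is formed as a racemate in the key step and is resolved without extra steps as a Mannich base of an (S)-amine, which then serves as the leaving group of the last coupling.
5. Order of ring formation: ring A (step 3), then the pyran ring of ring C (step 5); the two benzene rings are bought.

Key step: step 3

Remark: 1-(2,4,6-trihydroxyphenyl)butan-1-one is taken as purchased (otherwise one Friedel–Crafts acylation of phloroglucinol), and all triketone rings are drawn in the enol tautomer used for the target.

**Route**

Step 1
Reactants: 1 (E)-4-methoxypent-3-en-2-one; 2 geranyl bromide [(2E)-1-bromo-3,7-dimethylocta-2,6-diene]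
Product: 3 (2E,7E)-2-methoxy-8,12-dimethyltrideca-2,7,11-trien-4-one
Conditions: LiN(iPr)2, THF, −78 °C; then 2, N,N′-dimethylpropyleneurea, −78 → −20 °C
Reagents that add atoms: none
Why: Kinetic α′-deprotonation of the vinylogous ester (Stork–Danheiser-type enolate) and SN2 alkylation with the allylic bromide should give the α′-geranyl ketone with the E-alkene untouched.

Step 2
Reactants: 3 (2E,7E)-2-methoxy-8,12-dimethyltrideca-2,7,11-trien-4-one
Product: 4 rac-(2E,7E)-2-methoxy-5,8,12-trimethyltrideca-2,7,11-trien-4-one
Conditions: LiN(iPr)2, THF, −78 °C; then MeI, −78 → 0 °C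
Reagents that add atoms: iodomethane, CI
Why: A second kinetic α′-enolisation and SN2 methylation should install the methyl group; the new stereocentre is racemic and is erased by enolisation in step 3.

Step 3
Reactants: 4 rac-(2E,7E)-2-methoxy-5,8,12-trimethyltrideca-2,7,11-trien-4-one; 5 malonyl dichloride (propanedioyl dichloride)
Product: 9 rac-2-acetyl-4-[(2E)-3,7-dimethylocta-2,6-dien-1-yl]-3,5-dihydroxy-4-methylcyclohexa-2,5-dien-1-one, via silyl dienol ether 6 (not isolated), via keto acid chloride 7 (not isolated), via enol lactone 8 (not isolated)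
Conditions: LiN(iPr)2, Me3SiCl, THF, −78 °C; evaporate, pentane, filter; 5, CH2Cl2, −78 → −20 °C; then Et3N, 4-(dimethylamino)pyridine (10 mol %), −20 °C → rt; dilute aqueous HCl work-up
Reagents that add atoms: none
Why: Kinetic α′-deprotonation of 4 with in situ silylation gives dienol ether 6, whose tetrasubstituted terminus C4 attacks one acyl chloride of 5 (Mukaiyama-type C-acylation, bond C4–C5, Me3SiCl leaves) to give 7. The second acyl chloride is captured within the molecule by the vinylogous-ester oxygen with loss of MeCl (enol lactone 8), and Et3N/4-(dimethylamino)pyridine then relay this acyl group from oxygen to the β-diketone carbon C2 (bond C1–C2), the strongly acidic triketone enolate being the thermodynamic sink; direct C-acylation at C2 would lead to the same product. The closest known reaction type is the Effenberger cyclisation of ketone silyl enol ethers with malonyl dichloride to cyclic β-triketones, coupled with the nucleophile-catalysed rearrangement of enol esters to 2-acyl-1,3-diones. Ring A is the only ring closed, by a 6-exo-trig acyl substitution of C2 on C1. The new stereocentre C4 is formed without bias, since 6 is an achiral E/Z mixture and no chiral element is present, so 9 is racemic by design and its configuration is selected in step 4. The step needs attack through C4 and C2 rather than through the vinylogous methyl group, and carbon rather than oxygen in the ring closure; the first is secured by the α′-regiochemistry of the dienol ether, the second by the O-to-C relay and by quaternary C4, which rules out aromatisation to a hydroxypyrone or a phenol.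

Step 4
Reactants: 9 rac-2-acetyl-4-[(2E)-3,7-dimethylocta-2,6-dien-1-yl]-3,5-dihydroxy-4-methylcyclohexa-2,5-dien-1-one
Product: 10 (4R)-2-acetyl-4-[(2E)-3,7-dimethylocta-2,6-dien-1-yl]-3,5-dihydroxy-4-methyl-6-({methyl[(1S)-1-phenylethyl]amino}methyl)cyclohexa-2,5-dien-1-one
Conditions: paraformaldehyde, (S)-N-methyl-1-phenylethan-1-amine, EtOH, 40 °C; then 9, 0 °C → rt; crystallisation of the diastereomers (EtOAc–heptane) or chromatography
Reagents that add atoms: formaldehyde (as paraformaldehyde), C=O; (S)-N-methyl-1-phenylethan-1-amine, CN[C@@H](C)c1ccccc1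
Why: Mannich aminomethylation at C6, the only free nucleophilic ring carbon, turns the enantiomers of 9 into diastereomeric internal ammonium enolate salts that should be separable, the 4R isomer being assigned by single-crystal diffraction relative to the known (S)-centre; no new stereocentre is created.

Step 5
Reactants: 11 1-(2,4,6-trihydroxyphenyl)butan-1-one; 12 3-methylbut-2-enal
Product: 13 1-(5,7-dihydroxy-2,2-dimethyl-2H-chromen-8-yl)butan-1-one
Conditions: ethylenediammonium diacetate (10 mol %), toluene, 110 °C, N2
Reagents that add atoms: none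
Why: Knoevenagel-type condensation at a free ring carbon followed by oxa-6π electrocyclisation of the ortho-quinone methide through the oxygen ortho to the butanoyl group should give the 8-acyl chromene, the 6-acyl regioisomer being removed by chromatography if it forms.

Step 6
Reactants: 13 1-(5,7-dihydroxy-2,2-dimethyl-2H-chromen-8-yl)butan-1-one
Product: 14 1-{6-[(dimethylamino)methyl]-5,7-dihydroxy-2,2-dimethyl-2H-chromen-8-yl}butan-1-one
Conditions: bis(dimethylamino)methane, 1,4-dioxane, rt
Reagents that add atoms: bis(dimethylamino)methane, CN(C)CN(C)C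
Why: Phenolic Mannich reaction at C6, the only unsubstituted aromatic carbon, which is flanked by two hydroxyl groups.

Step 7
Reactants: 14 1-{6-[(dimethylamino)methyl]-5,7-dihydroxy-2,2-dimethyl-2H-chromen-8-yl}butan-1-one; 11 1-(2,4,6-trihydroxyphenyl)butan-1-one
Product: 15 1-{3-[(8-butanoyl-5,7-dihydroxy-2,2-dimethyl-2H-chromen-6-yl)methyl]-2,4,6-trihydroxyphenyl}butan-1-one
Conditions: 11 (4 equiv), 1,4-dioxane, 100 °C, N2
Reagents that add atoms: none
Why: Thermal loss of dimethylamine from the phenolic Mannich base should give an ortho-quinone methide that is trapped by a ring carbon of 11 (Friedel–Crafts-type conjugate addition), the excess of 11 suppressing double alkylation.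

Step 8
Reactants: 10 (4R)-2-acetyl-4-[(2E)-3,7-dimethylocta-2,6-dien-1-yl]-3,5-dihydroxy-4-methyl-6-({methyl[(1S)-1-phenylethyl]amino}methyl)cyclohexa-2,5-dien-1-one; 15 1-{3-[(8-butanoyl-5,7-dihydroxy-2,2-dimethyl-2H-chromen-6-yl)methyl]-2,4,6-trihydroxyphenyl}butan-1-one
Product: 16 (4R)-2-acetyl-6-({3-butanoyl-5-[(8-butanoyl-5,7-dihydroxy-2,2-dimethyl-2H-chromen-6-yl)methyl]-2,4,6-trihydroxyphenyl}methyl)-4-[(2E)-3,7-dimethylocta-2,6-dien-1-yl]-3,5-dihydroxy-4-methylcyclohexa-2,5-dien-1-one (CNP0103039.1)
Conditions: 1,4-dioxane, 70 °C, N2
Reagents that add atoms: none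
Why: The Mannich base of the cyclic triketone should lose the amine on mild heating to give a 2-methylene-1,3,5-trione (a vinylogous quinone methide) that is captured by the single free aromatic carbon of ring B (conjugate addition / Friedel–Crafts alkylation), while quaternary C4 cannot epimerise.

**Compound list**

1 | (E)-4-methoxypent-3-en-2-one | CO/C(C)=C/C(C)=O | starting material
2 | geranyl bromide, (2E)-1-bromo-3,7-dimethylocta-2,6-diene | BrC/C=C(\C)CCC=C(C)C | starting material
3 | (2E,7E)-2-methoxy-8,12-dimethyltrideca-2,7,11-trien-4-one | CO/C(C)=C/C(=O)CC/C=C(\C)CCC=C(C)C | intermediate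
4 | rac-(2E,7E)-2-methoxy-5,8,12-trimethyltrideca-2,7,11-trien-4-one | CO/C(C)=C/C(=O)C(C)C/C=C(\C)CCC=C(C)C | intermediate
5 | malonyl dichloride (propanedioyl dichloride) | O=C(Cl)CC(Cl)=O | starting material
6 | {[(2E,7E)-2-methoxy-5,8,12-trimethyltrideca-2,4,7,11-tetraen-4-yl]oxy}trimethylsilane (4E/4Z mixture) | CO/C(C)=C/C(O[Si](C)(C)C)=C(C)C/C=C(\C)CCC=C(C)C | intermediate (not isolated)
7 | rac-(6E)-4-[(2E)-3,7-dimethylocta-2,6-dien-1-yl]-7-methoxy-4-methyl-3,5-dioxooct-6-enoyl chloride | ClC(=O)CC(=O)C(C)(C/C=C(\C)CCC=C(C)C)C(=O)/C=C(\C)OC | intermediate (not isolated)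
8 | rac-5-[(2E)-3,7-dimethylocta-2,6-dien-1-yl]-5-methyl-6-(2-oxopropylidene)oxane-2,4-dione | CC(=O)C=C1OC(=O)CC(=O)C1(C)C/C=C(\C)CCC=C(C)C | intermediate (not isolated)
9 | rac-2-acetyl-4-[(2E)-3,7-dimethylocta-2,6-dien-1-yl]-3,5-dihydroxy-4-methylcyclohexa-2,5-dien-1-one | O=C1C=C(O)C(C)(C/C=C(\C)CCC=C(C)C)C(O)=C1C(C)=O | intermediate
10 | (4R)-2-acetyl-4-[(2E)-3,7-dimethylocta-2,6-dien-1-yl]-3,5-dihydroxy-4-methyl-6-({methyl[(1S)-1-phenylethyl]amino}methyl)cyclohexa-2,5-dien-1-one | C[C@@H](c1ccccc1)N(C)CC1=C(O)[C@@](C)(C/C=C(\C)CCC=C(C)C)C(O)=C(C(C)=O)C1=O | intermediate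
11 | 1-(2,4,6-trihydroxyphenyl)butan-1-one | CCCC(=O)c1c(O)cc(O)cc1O | starting material
12 | 3-methylbut-2-enal | CC(C)=CC=O | starting material
13 | 1-(5,7-dihydroxy-2,2-dimethyl-2H-chromen-8-yl)butan-1-one | CCCC(=O)c1c(O)cc(O)c2c1OC(C)(C)C=C2 | intermediate
14 | 1-{6-[(dimethylamino)methyl]-5,7-dihydroxy-2,2-dimethyl-2H-chromen-8-yl}butan-1-one | CCCC(=O)c1c(O)c(CN(C)C)c(O)c2c1OC(C)(C)C=C2 | intermediate
15 | 1-{3-[(8-butanoyl-5,7-dihydroxy-2,2-dimethyl-2H-chromen-6-yl)methyl]-2,4,6-trihydroxyphenyl}butan-1-one | CCCC(=O)c1c(O)cc(O)c(Cc2c(O)c3c(c(C(=O)CCC)c2O)OC(C)(C)C=C3)c1O | intermediate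
16 | CNP0103039.1, (4R)-2-acetyl-6-({3-butanoyl-5-[(8-butanoyl-5,7-dihydroxy-2,2-dimethyl-2H-chromen-6-yl)methyl]-2,4,6-trihydroxyphenyl}methyl)-4-[(2E)-3,7-dimethylocta-2,6-dien-1-yl]-3,5-dihydroxy-4-methylcyclohexa-2,5-dien-1-one | CCCC(=O)c1c(O)c(CC2=C(O)[C@@](C)(C/C=C(\C)CCC=C(C)C)C(O)=C(C(C)=O)C2=O)c(O)c(Cc2c(O)c3c(c(C(=O)CCC)c2O)OC(C)(C)C=C3)c1O | target

**Step count**

Total steps: 8. Longest linear sequence: 5 steps (steps 1, 2, 3, 4 and 8).

**Steps most likely to fail**

Step 3 (key step). Enolisation and silylation may take place at the vinylogous methyl group instead of at C4–H, and the tethered acyl chloride may close through oxygen without relay to carbon (pyranone formation), so that material is diverted from the carbocycle. The fallback sets out from 2 and comes back to the route at 9. Commercial 1-(2,4,6-trihydroxy-3-methylphenyl)ethan-1-one F1 would be treated with NaOMe in MeOH and 2 at 0 °C. Alkylative dearomatisation of F1 at its methyl-bearing ring carbon, the position that is also attacked in gem-dialkylations of acylphloroglucinols, should give rac-9. In this variant ring A is bought as an arene and the quaternary carbon is made by C-alkylation instead of by ring construction; O-geranyl ethers and the aromatic regioisomer would be removed by chromatography.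

Step 4. The two diastereomeric Mannich bases may co-crystallise or fail to separate, and retro-Mannich loss of the amine may be followed by dimerisation of ring A through a CH2 bridge. The fallback sets out from 9 and comes back at 10. The enantiomers of 9 would be separated by preparative supercritical-fluid chromatography on an amylose tris(3,5-dimethylphenylcarbamate) phase, which should deliver the dextro- and laevorotatory forms separately, one of them being (4R)-2-acetyl-4-[(2E)-3,7-dimethylocta-2,6-dien-1-yl]-3,5-dihydroxy-4-methylcyclohexa-2,5-dien-1-one F2. The enantiomer F2 would then be aminomethylated under the conditions of step 4 to give 10 as a single diastereomer. This replaces diastereomer separation by resolution of enantiomers on a chiral phase.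

Step 8. The methylene-triketone released from 10 may condense with itself, and the existing bridge of 15 may exchange by retro-Friedel–Crafts fragmentation and recombination, which would scramble the three rings. The fallback sets out from 10 and 11 and comes back at 16, with the order of bridge formation reversed. Compound 10 would be heated with an excess of 11 (1,4-dioxane, 70 °C) to give (4R)-2-acetyl-6-[(3-butanoyl-2,4,6-trihydroxyphenyl)methyl]-4-[(2E)-3,7-dimethylocta-2,6-dien-1-yl]-3,5-dihydroxy-4-methylcyclohexa-2,5-dien-1-one F3, the excess of the simple phenol outrunning self-condensation. The bis-ring intermediate F3 would then be alkylated at its one free aromatic carbon by the ortho-quinone methide released from 14 (1,4-dioxane, 100 °C) to give 16.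

**Further compounds**

F1 | step 3 | 1-(2,4,6-trihydroxy-3-methylphenyl)ethan-1-one | CC(=O)c1c(O)cc(O)c(C)c1O
F2 | step 4 | (4R)-2-acetyl-4-[(2E)-3,7-dimethylocta-2,6-dien-1-yl]-3,5-dihydroxy-4-methylcyclohexa-2,5-dien-1-one | O=C1C=C(O)[C@@](C)(C/C=C(\C)CCC=C(C)C)C(O)=C1C(C)=O
F3 | step 8 | (4R)-2-acetyl-6-[(3-butanoyl-2,4,6-trihydroxyphenyl)methyl]-4-[(2E)-3,7-dimethylocta-2,6-dien-1-yl]-3,5-dihydroxy-4-methylcyclohexa-2,5-dien-1-one | CCCC(=O)c1c(O)cc(O)c(CC2=C(O)[C@@](C)(C/C=C(\C)CCC=C(C)C)C(O)=C(C(C)=O)C2=O)c1O
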